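**Retrosynthetic overview**

1. Last bond: C11=C12 by Wittig olefination between a C15 keto-aldehyde (ring A, C7–C11, C19 laurate already in place) and a C25 polyenyl ylide. The C25 salt comes from a ring E C15 hydroxy-aldehyde ((R)-α-ionone as chiral pool, C3′ by CBS reduction) and a C10 bis(phosphonium) salt (bond C11′=C12′).
2. C8–C9 by Nozaki–Hiyama–Kishi coupling of the ring A acetaldehyde with a C4 iodoalkene made from but-2-yne-1,4-diol; then laurate at C19 and MnO2 oxidation at C8 and C11.
3. Ring A by reductive ring closure at C3–C4 of an achiral, acyclic aldehyde–dienoate that is made in four steps from 2,2-dimethylpent-4-enoic acid.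
4. Feature used: in ring A the carbinol carbon C3 is bonded to the methylene C4, C4 is the δ-carbon of the chain C8(=O)–C7–C6=C5–C4, and the tetrasubstituted C5=C6 bond lies β,γ to the C8 carbonyl. This is the imprint of a 1,6-addition of a C3 ketyl to a C8 2,4-dienoate followed by protonation at C7.
5. Ring order: ring A is the only ring formed (step 5); ring E is bought with (R)-α-ionone.

Key step: step 5

Remark on the chemistry: the Wittig steps 20 and 21 first give E/Z mixtures at the new double bond; these are equilibrated to E by gentle warming in the dark, so only the all-E formulas are listed.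

**Route**

Step 1
Reactants: 1 2,2-dimethylpent-4-enoic acid; 2 methyl acetate
Product: 4 methyl 4,4-dimethyl-3-oxohept-6-enoate, via 2,2-dimethylpent-4-enoyl chloride 3 (not isolated)
Conditions: (COCl)2, cat. DMF, CH2Cl2, 0 °C to rt; then added to 2/LiN(i-Pr)2 (2.2 equiv each), THF, −78 °C; aq. NH4Cl
Reagents that add atoms: none
Why: Crossed Claisen-type C-acylation of the lithium enolate of methyl acetate by an acid chloride that can neither enolize nor form a ketene because its α-carbon is quaternary.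

Step 2
Reactants: 4 methyl 4,4-dimethyl-3-oxohept-6-enoate
Product: 5 methyl (2Z)-4,4-dimethyl-3-{[(trifluoromethyl)sulfonyl]oxy}hepta-2,6-dienoate
Conditions: NaH, Et2O, 0 °C; then (CF3SO2)2O, 0 °C
Reagents that add atoms: trifluoromethanesulfonic anhydride, O=S(=O)(OS(=O)(=O)C(F)(F)F)C(F)(F)F
Why: O-Sulfonylation of the chelated sodium enolate of the β-keto ester gives the (Z)-enol triflate, and only C2 can be deprotonated because C4 is quaternary.

Step 3
Reactants: 5 methyl (2Z)-4,4-dimethyl-3-{[(trifluoromethyl)sulfonyl]oxy}hepta-2,6-dienoate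
Product: 6 methyl (2Z)-4,4-dimethyl-6-oxo-3-{[(trifluoromethyl)sulfonyl]oxy}hex-2-enoate
Conditions: O3, CH2Cl2, −78 °C (indicator dye marks the end point); then PPh3, −78 °C to rt
Reagents that add atoms: ozone, [O-][O+]=O
Why: Ozonolysis with reductive work-up cleaves only the electron-rich terminal alkene, since the enol triflate double bond carries two acceptor groups and is inert to ozone at this temperature.

Step 4
Reactants: 6 methyl (2Z)-4,4-dimethyl-6-oxo-3-{[(trifluoromethyl)sulfonyl]oxy}hex-2-enoate; 7 4,4,5,5-tetramethyl-2-(prop-1-en-2-yl)-1,3,2-dioxaborolane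
Product: 8 methyl (2E)-4,4-dimethyl-6-oxo-3-(prop-1-en-2-yl)hex-2-enoate
Conditions: PdCl2(dppf) (5 mol%), K3PO4, THF/H2O, 40 °C
Reagents that add atoms: none
Why: Suzuki–Miyaura coupling of the alkenyl triflate with retention of double-bond geometry under a mild phosphate base that the aldehyde tolerates.

Step 5
Reactants: 8 methyl (2E)-4,4-dimethyl-6-oxo-3-(prop-1-en-2-yl)hex-2-enoate
Product: 10 methyl 2-[(4R)-4-hydroxy-2,6,6-trimethylcyclohex-1-en-1-yl]acetate, via trivalent samarium dienolate 9 (not isolated)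
Conditions: SmI2 (2.4 equiv), 2,2′-bis(diphenylphosphoryl)-1,1′-binaphthyl [BINAPO] (2.6 equiv, enantiomer that furnishes (R)-10), t-BuOH (4 equiv), THF, −78 °C, slow addition of 8 (final 0.01 M); aq. Na2S2O3/NaHCO3
Reagents that add atoms: none
Why: Proposed new method: electron transfer from BINAPO-ligated divalent samarium to the aldehyde gives a trivalent samarium ketyl at C3 that adds to C4, the unsubstituted δ-terminus of the C8 dienoate; a second electron turns the allyl radical spread over C5–C6–C7 into dienolate 9, and tert-butanol protonates it at C7 (the α-carbon, kinetic site), which leaves the tetrasubstituted C5=C6 bond out of conjugation exactly as in the target. The closest known reaction type is the SmI2-mediated ketyl–olefin cyclization onto α,β-unsaturated esters, used here in its vinylogous 1,6-sense, together with ligand-controlled enantioselective SmI2 ketyl couplings; neither has been shown for a dienoate or for an aliphatic aldehyde that lacks a second binding site. Ring A closes in a 6-endo-trig radical mode at C4, and the substitution pattern shuts the alternatives, since attack at C5 would leave a primary radical, attack at C7 would be 5-endo and attack at C6 would make a four-membered ring. The only new stereocenter, C3, is set under reagent control: the ketyl oxygen stays bound to trivalent samarium inside the C2-symmetric pocket of the bis(phosphine oxide), and of the two mirror-image chair-like transition states the one that turns the gem-dimethyl carbon away from a P-phenyl wall should lead to (R) when the ligand is of the appropriate handedness. The step needs chemoselectivity (closure faster than pinacol coupling or simple carbonyl reduction, helped by slow addition at high dilution onto an activated acceptor), regioselective α-protonation (bulky proton source at −78 °C) and enantioselectivity, which is the open point.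

Step 6
Reactants: 10 methyl 2-[(4R)-4-hydroxy-2,6,6-trimethylcyclohex-1-en-1-yl]acetate
Product: 11 2-[(4R)-4-hydroxy-2,6,6-trimethylcyclohex-1-en-1-yl]acetaldehyde
Conditions: i-Bu2AlH (2.3 equiv), CH2Cl2, −78 °C; MeOH, then aq. potassium sodium tartrate
Reagents that add atoms: none
Why: Partial reduction of the ester stops at the aluminium hemiacetal at −78 °C and gives the aldehyde on work-up, the first hydride equivalent being used up by the free hydroxyl.

Step 7
Reactants: 12 but-2-yne-1,4-diol
Product: 13 (2E)-2-(tributylstannyl)but-2-ene-1,4-diol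
Conditions: Bu3SnH, PdCl2(PPh3)2 (2 mol%), THF, 0 °C to rt
Reagents that add atoms: tributyltin hydride, CCCC[SnH](CCCC)CCCC
Why: Palladium-catalysed syn-hydrostannation of a symmetric alkyne raises no regiochemical question and places tin and hydrogen cis, which fixes the later C9=C10 geometry.

Step 8
Reactants: 13 (2E)-2-(tributylstannyl)but-2-ene-1,4-diol
Product: 14 (2E)-4-{[tert-butyl(dimethyl)silyl]oxy}-2-(tributylstannyl)but-2-en-1-ol
Conditions: t-BuMe2SiCl (1.0 equiv), imidazole, CH2Cl2, −20 °C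
Reagents that add atoms: tert-butyldimethylsilyl chloride, CC(C)(C)[Si](C)(C)Cl
Why: Monosilylation occurs at the primary hydroxyl remote from the bulky tributylstannyl group (steric differentiation of the two alcohols).

Step 9
Reactants: 14 (2E)-4-{[tert-butyl(dimethyl)silyl]oxy}-2-(tributylstannyl)but-2-en-1-ol
Product: 15 (2E)-4-{[tert-butyl(dimethyl)silyl]oxy}-2-iodobut-2-en-1-ol
Conditions: I2, CH2Cl2, 0 °C
Reagents that add atoms: iodine, II
Why: Iododestannylation replaces tin by iodine with retention of alkene geometry.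

Step 10
Reactants: 11 2-[(4R)-4-hydroxy-2,6,6-trimethylcyclohex-1-en-1-yl]acetaldehyde; 15 (2E)-4-{[tert-butyl(dimethyl)silyl]oxy}-2-iodobut-2-en-1-ol
Product: 16 (3E)-5-{[tert-butyl(dimethyl)silyl]oxy}-1-[(4R)-4-hydroxy-2,6,6-trimethylcyclohex-1-en-1-yl]-3-(hydroxymethyl)pent-3-en-2-ol (both epimers at C2 of the pentenol, which is C8 of the target)
Conditions: CrCl2 (6 equiv), NiCl2 (2 mol%), DMSO, rt
Reagents that add atoms: none
Why: Nozaki–Hiyama–Kishi coupling, in which the alkenylchromium species adds to the enolizable β,γ-unsaturated aldehyde without deprotonating it and tolerates free hydroxyls, forms C8–C9 and a C8 carbinol whose configuration is irrelevant because it is oxidized in step 13.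

Step 11
Reactants: 16 the triol mono-silyl ether of step 10; 17 dodecanoyl chloride
Product: 18 (2E)-4-{[tert-butyl(dimethyl)silyl]oxy}-2-{1-hydroxy-2-[(4R)-4-hydroxy-2,6,6-trimethylcyclohex-1-en-1-yl]ethyl}but-2-en-1-yl dodecanoate
Conditions: 17 (1.05 equiv), 2,4,6-collidine, CH2Cl2, −78 to −40 °C
Reagents that add atoms: none
Why: Acylation with one equivalent of acid chloride and a hindered pyridine base at low temperature selects the only primary hydroxyl (C19) over the two secondary ones.

Step 12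
Reactants: 18 the silyl ether laurate of step 11
Product: 19 (2E)-4-hydroxy-2-{1-hydroxy-2-[(4R)-4-hydroxy-2,6,6-trimethylcyclohex-1-en-1-yl]ethyl}but-2-en-1-yl dodecanoate
Conditions: HF·pyridine, pyridine, THF, 0 °C
Reagents that add atoms: none
Why: Buffered fluoride cleaves the primary silyl ether without ester cleavage or base-induced acyl migration.

Step 13
Reactants: 19 the triol laurate of step 12
Product: 20 (2E)-2-{[(4R)-4-hydroxy-2,6,6-trimethylcyclohex-1-en-1-yl]acetyl}-4-oxobut-2-en-1-yl dodecanoate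
Conditions: MnO2 (activated, large excess), CH2Cl2, rt
Reagents that add atoms: none
Why: MnO2 oxidizes only allylic alcohols, so the primary C11–OH gives the enal and the secondary C8–OH the enone while the homoallylic C3–OH of ring A stays.

Step 14
Reactants: 21 (3E)-4-[(1R)-2,6,6-trimethylcyclohex-2-en-1-yl]but-3-en-2-one [(R)-α-ionone]; 22 diethyl (cyanomethyl)phosphonate
Product: 23 (2E,4E)-3-methyl-5-[(1R)-2,6,6-trimethylcyclohex-2-en-1-yl]penta-2,4-dienenitrile
Conditions: NaH, THF, 0 °C to rt; chromatographic removal of the (2Z)-isomer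
Reagents that add atoms: none
Why: Horner–Wadsworth–Emmons olefination of the methyl ketone should give mainly the (2E)-dienenitrile and is run before the ring is oxidized, so that C6′–H is not yet acidified.

Step 15
Reactants: 23 the dienenitrile of step 14
Product: 24 (2E,4E)-3-methyl-5-[(1R)-2,6,6-trimethyl-4-oxocyclohex-2-en-1-yl]penta-2,4-dienenitrile
Conditions: Rh2(caprolactamate)4 (1 mol%), t-BuOOH (5 equiv), K2CO3, CH2Cl2, rt
Reagents that add atoms: tert-butyl hydroperoxide, CC(C)(C)OO
Why: Catalytic allylic oxidation by tert-butylperoxyl radicals converts the ring CH2 next to the trisubstituted alkene into the enone, the electron-poor dienenitrile being unreactive toward these radicals.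

Step 16
Reactants: 24 the enone nitrile of step 15
Product: 25 (2E,4E)-5-[(1R,4R)-4-hydroxy-2,6,6-trimethylcyclohex-2-en-1-yl]-3-methylpenta-2,4-dienenitrile
Conditions: (S)-2-methyl-CBS-oxazaborolidine (20 mol%), catecholborane, toluene, −78 °C
Reagents that add atoms: none
Why: CBS reduction under catalyst control, with the alkene flank of the enone as the large and the CH2 flank as the small group, delivers hydride so that C3′ becomes (R), trans to the C6′ side chain, overriding the weak bias of the substrate.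

Step 17
Reactants: 25 the hydroxy nitrile of step 16
Product: 26 (2E,4E)-5-[(1R,4R)-4-hydroxy-2,6,6-trimethylcyclohex-2-en-1-yl]-3-methylpenta-2,4-dienal
Conditions: i-Bu2AlH (2.5 equiv), CH2Cl2, −78 °C; aq. potassium sodium tartrate, then wet silica gel
Reagents that add atoms: water, O
Why: Hydride addition to the nitrile stops at the aluminium aldimine, which is hydrolysed to the aldehyde on work-up, one hydride equivalent being taken by the hydroxyl.

Step 18
Reactants: 27 (2E,4E,6E)-2,7-dimethylocta-2,4,6-trienedial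
Product: 28 (2E,4E,6E)-2,7-dimethylocta-2,4,6-triene-1,8-diol
Conditions: NaBH4, MeOH/THF, 0 °C
Reagents that add atoms: none
Why: Borohydride reduces both conjugated aldehydes in the 1,2-sense.

Step 19
Reactants: 28 (2E,4E,6E)-2,7-dimethylocta-2,4,6-triene-1,8-diol
Product: 29 [(2E,4E,6E)-2,7-dimethylocta-2,4,6-triene-1,8-diyl]bis(triphenylphosphonium) dibromide
Conditions: PPh3·HBr (2.1 equiv), MeOH, rt
Reagents that add atoms: triphenylphosphine hydrobromide, [Br-].c1ccccc1[PH+](c1ccccc1)c1ccccc1
Why: Triphenylphosphine hydrobromide converts the allylic alcohols through the stabilized polyenyl cation into the bis(phosphonium) salt, and 28 has no other acid-sensitive group.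

Step 20
Reactants: 26 the ring E C15 hydroxy-aldehyde of step 17; 29 the C10 bis(phosphonium) dibromide
Product: 31 {(2E,4E,6E,8E,10E,12E)-13-[(1R,4R)-4-hydroxy-2,6,6-trimethylcyclohex-2-en-1-yl]-2,7,11-trimethyltrideca-2,4,6,8,10,12-hexaen-1-yl}triphenylphosphonium bromide, via monoylide 30 (not isolated)
Conditions: 29 (3 equiv), NaOMe (1.0 equiv relative to 26), MeOH/CH2Cl2, 0 °C to rt; excess 29 recovered
Reagents that add atoms: none
Why: Wittig olefination with one equivalent of base, in which the monoylide of the doubly charged salt forms preferentially and an excess of 29 suppresses double condensation; the acid-sensitive allylic C3′–OH never meets acid because it rides on the aldehyde partner.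

Step 21
Reactants: 20 the ring A keto-aldehyde laurate of step 13; 31 the C25 phosphonium bromide
Product: 33 target, (3R,3′R,6′R)-siphonaxanthin 19-dodecanoate, via C25 ylide 32 (not isolated)
Conditions: 1,2-epoxybutane (solvent and HBr acceptor), 60 °C, dark, argon; then heptane/EtOAc, 80 °C for E/Z equilibration
Reagents that add atoms: none
Why: Wittig olefination under neutral conditions, where the epoxide takes up HBr and releases the ylide in low stationary concentration, is compatible with the free hydroxyls, the allylic laurate and the enolizable enedione, and gentle heating equilibrates the new C11=C12 bond to E.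

**Compound list**

1 | 2,2-dimethylpent-4-enoic acid | C=CCC(C)(C)C(O)=O | starting material
2 | methyl acetate | COC(C)=O | starting material
3 | 2,2-dimethylpent-4-enoyl chloride | C=CCC(C)(C)C(Cl)=O | intermediate
4 | methyl 4,4-dimethyl-3-oxohept-6-enoate | COC(=O)CC(=O)C(C)(C)CC=C | intermediate
5 | methyl (2Z)-4,4-dimethyl-3-{[(trifluoromethyl)sulfonyl]oxy}hepta-2,6-dienoate | COC(=O)/C=C(\OS(=O)(=O)C(F)(F)F)C(C)(C)CC=C | intermediate
6 | methyl (2Z)-4,4-dimethyl-6-oxo-3-{[(trifluoromethyl)sulfonyl]oxy}hex-2-enoate | COC(=O)/C=C(\OS(=O)(=O)C(F)(F)F)C(C)(C)CC=O | intermediate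
7 | 4,4,5,5-tetramethyl-2-(prop-1-en-2-yl)-1,3,2-dioxaborolane | CC(=C)B1OC(C)(C)C(C)(C)O1 | starting material
8 | methyl (2E)-4,4-dimethyl-6-oxo-3-(prop-1-en-2-yl)hex-2-enoate | COC(=O)/C=C(\C(C)=C)C(C)(C)CC=O | intermediate
9 | bis(diiodosamarium) dienolate–alkoxide of 10 (trivalent samarium on the ketene acetal oxygen and on O3) | COC(O[Sm](I)I)=CC1=C(C)C[C@@H](O[Sm](I)I)CC1(C)C | intermediate
10 | methyl 2-[(4R)-4-hydroxy-2,6,6-trimethylcyclohex-1-en-1-yl]acetate | COC(=O)CC1=C(C)C[C@@H](O)CC1(C)C | intermediate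
11 | 2-[(4R)-4-hydroxy-2,6,6-trimethylcyclohex-1-en-1-yl]acetaldehyde | O=CCC1=C(C)C[C@@H](O)CC1(C)C | intermediate
12 | but-2-yne-1,4-diol | OCC#CCO | starting material
13 | (2E)-2-(tributylstannyl)but-2-ene-1,4-diol | OC/C(=C\CO)[Sn](CCCC)(CCCC)CCCC | intermediate
14 | (2E)-4-{[tert-butyl(dimethyl)silyl]oxy}-2-(tributylstannyl)but-2-en-1-ol | OC/C(=C\CO[Si](C)(C)C(C)(C)C)[Sn](CCCC)(CCCC)CCCC | intermediate
15 | (2E)-4-{[tert-butyl(dimethyl)silyl]oxy}-2-iodobut-2-en-1-ol | OC/C(I)=C\CO[Si](C)(C)C(C)(C)C | intermediate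
16 | (3E)-5-{[tert-butyl(dimethyl)silyl]oxy}-1-[(4R)-4-hydroxy-2,6,6-trimethylcyclohex-1-en-1-yl]-3-(hydroxymethyl)pent-3-en-2-ol, both C2 epimers | OC\C(=C/CO[Si](C)(C)C(C)(C)C)C(O)CC1=C(C)C[C@@H](O)CC1(C)C | intermediate
17 | dodecanoyl chloride | CCCCCCCCCCCC(Cl)=O | starting material
18 | (2E)-4-{[tert-butyl(dimethyl)silyl]oxy}-2-{1-hydroxy-2-[(4R)-4-hydroxy-2,6,6-trimethylcyclohex-1-en-1-yl]ethyl}but-2-en-1-yl dodecanoate | CCCCCCCCCCCC(=O)OC\C(=C/CO[Si](C)(C)C(C)(C)C)C(O)CC1=C(C)C[C@@H](O)CC1(C)C | intermediate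
19 | (2E)-4-hydroxy-2-{1-hydroxy-2-[(4R)-4-hydroxy-2,6,6-trimethylcyclohex-1-en-1-yl]ethyl}but-2-en-1-yl dodecanoate | CCCCCCCCCCCC(=O)OC\C(=C/CO)C(O)CC1=C(C)C[C@@H](O)CC1(C)C | intermediate
20 | (2E)-2-{[(4R)-4-hydroxy-2,6,6-trimethylcyclohex-1-en-1-yl]acetyl}-4-oxobut-2-en-1-yl dodecanoate | CCCCCCCCCCCC(=O)OC\C(=C/C=O)C(=O)CC1=C(C)C[C@@H](O)CC1(C)C | intermediate
21 | (3E)-4-[(1R)-2,6,6-trimethylcyclohex-2-en-1-yl]but-3-en-2-one, (R)-α-ionone | CC(=O)/C=C/[C@H]1C(C)=CCCC1(C)C | starting material
22 | diethyl (cyanomethyl)phosphonate | CCOP(=O)(CC#N)OCC | starting material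
23 | (2E,4E)-3-methyl-5-[(1R)-2,6,6-trimethylcyclohex-2-en-1-yl]penta-2,4-dienenitrile | N#C/C=C(C)/C=C/[C@H]1C(C)=CCCC1(C)C | intermediate
24 | (2E,4E)-3-methyl-5-[(1R)-2,6,6-trimethyl-4-oxocyclohex-2-en-1-yl]penta-2,4-dienenitrile | N#C/C=C(C)/C=C/[C@H]1C(C)=CC(=O)CC1(C)C | intermediate
25 | (2E,4E)-5-[(1R,4R)-4-hydroxy-2,6,6-trimethylcyclohex-2-en-1-yl]-3-methylpenta-2,4-dienenitrile | N#C/C=C(C)/C=C/[C@H]1C(C)=C[C@H](O)CC1(C)C | intermediate
26 | (2E,4E)-5-[(1R,4R)-4-hydroxy-2,6,6-trimethylcyclohex-2-en-1-yl]-3-methylpenta-2,4-dienal | O=C/C=C(C)/C=C/[C@H]1C(C)=C[C@H](O)CC1(C)C | intermediate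
27 | (2E,4E,6E)-2,7-dimethylocta-2,4,6-trienedial | O=C/C(C)=C/C=C/C=C(C)/C=O | starting material
28 | (2E,4E,6E)-2,7-dimethylocta-2,4,6-triene-1,8-diol | OC/C(C)=C/C=C/C=C(C)/CO | intermediate
29 | [(2E,4E,6E)-2,7-dimethylocta-2,4,6-triene-1,8-diyl]bis(triphenylphosphonium) dibromide | [Br-].[Br-].c1ccccc1[P+](c1ccccc1)(c1ccccc1)C/C(C)=C/C=C/C=C(C)/C[P+](c1ccccc1)(c1ccccc1)c1ccccc1 | intermediate
30 | monoylide of 29, [(2E,4E,6E)-2,7-dimethyl-8-(triphenyl-λ5-phosphanylidene)octa-2,4,6-trien-1-yl]triphenylphosphonium bromide | [Br-].c1ccccc1P(c1ccccc1)(c1ccccc1)=C/C(C)=C/C=C/C=C(C)/C[P+](c1ccccc1)(c1ccccc1)c1ccccc1 | intermediate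
31 | {(2E,4E,6E,8E,10E,12E)-13-[(1R,4R)-4-hydroxy-2,6,6-trimethylcyclohex-2-en-1-yl]-2,7,11-trimethyltrideca-2,4,6,8,10,12-hexaen-1-yl}triphenylphosphonium bromide | [Br-].c1ccccc1[P+](c1ccccc1)(c1ccccc1)C/C(C)=C/C=C/C=C(C)/C=C/C=C(C)/C=C/[C@H]1C(C)=C[C@H](O)CC1(C)C | intermediate
32 | ylide of 31, (1R,4R)-3,5,5-trimethyl-4-[(1E,3E,5E,7E,9E,11E)-3,7,12-trimethyl-13-(triphenyl-λ5-phosphanylidene)trideca-1,3,5,7,9,11-hexaen-1-yl]cyclohex-2-en-1-ol | c1ccccc1P(c1ccccc1)(c1ccccc1)=C/C(C)=C/C=C/C=C(C)/C=C/C=C(C)/C=C/[C@H]1C(C)=C[C@H](O)CC1(C)C | intermediate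
33 | (3R,3′R,6′R)-3,3′-dihydroxy-8-oxo-7,8-dihydro-β,ε-caroten-19-yl dodecanoate (all-E in the usual carotenoid sense) | CCCCCCCCCCCC(=O)OC\C(=C/C=C/C(C)=C/C=C/C=C(C)/C=C/C=C(C)/C=C/[C@H]1C(C)=C[C@H](O)CC1(C)C)C(=O)CC1=C(C)C[C@@H](O)CC1(C)C | target

**Step count and risks**

Total step count: 21. Longest linear sequence: 11 steps (steps 1–6, 10–13, 21).

Steps most likely to fail:

Step 5 (bears the label). What may go wrong: intermolecular pinacol coupling or simple carbonyl reduction outrunning the 6-endo closure, and too little facial discrimination by the ligand, so that C3 is formed with low enantiomeric enrichment. The fallback uses known chemistry, gives up the C3–C4 closure and buys the stereocenter; it sets out from 2 (methyl acetate) and comes back at 10. Commercial (4R,6R)-4-hydroxy-2,2,6-trimethylcyclohexan-1-one F1 is silylated (t-BuMe2SiCl, imidazole, DMF) to (4R,6R)-4-{[tert-butyl(dimethyl)silyl]oxy}-2,2,6-trimethylcyclohexan-1-one F2. KN(SiMe3)2 and N-phenylbis(trifluoromethanesulfonimide) in THF at −78 °C give (4R)-4-{[tert-butyl(dimethyl)silyl]oxy}-2,6,6-trimethylcyclohex-1-en-1-yl trifluoromethanesulfonate F3, the only possible regioisomer because the other α-carbon is quaternary. The zinc enolate of 2 (LiN(i-Pr)2, then ZnCl2) is coupled with F3 under zerovalent palladium catalysis (Pd(dba)2, P(t-Bu)3, THF; Negishi coupling of a Reformatsky-type reagent) to methyl 2-[(4R)-4-{[tert-butyl(dimethyl)silyl]oxy}-2,6,6-trimethylcyclohex-1-en-1-yl]acetate F4. HF·pyridine in THF then frees 10.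

Step 16. What may go wrong: catalyst control too weak against the conformational bias of the substrate, so that hydride is delivered to both faces and C3′ epimers result. The fallback sets out from 24 and comes back at 25. Luche reduction (NaBH4, CeCl3·7H2O, MeOH, −78 °C) gives the allylic alcohols; the trans-isomer is 25 itself and the cis-isomer, (2E,4E)-5-[(1R,4S)-4-hydroxy-2,6,6-trimethylcyclohex-2-en-1-yl]-3-methylpenta-2,4-dienenitrile F5, is separated by chromatography. Mitsunobu reaction of F5 (4-nitrobenzoic acid, PPh3, diisopropyl azodicarboxylate, THF, 0 °C) inverts C3′ to (1R,4R)-4-[(1E,3E)-4-cyano-3-methylbuta-1,3-dien-1-yl]-3,5,5-trimethylcyclohex-2-en-1-yl 4-nitrobenzoate F6, and K2CO3 in MeOH releases 25.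

Step 21. What may go wrong: deprotonation at C7 or conjugate addition to the enedione aldehyde 20 by the ylide, and loss of material during E/Z equilibration. The fallback carries C8 as the carbinol through the olefination; it sets out from 19 and 31 and comes back at 33. Triol 19 is oxidized only at the primary allylic position (TEMPO, PhI(OAc)2, CH2Cl2) to (2E)-2-{1-hydroxy-2-[(4R)-4-hydroxy-2,6,6-trimethylcyclohex-1-en-1-yl]ethyl}-4-oxobut-2-en-1-yl dodecanoate F7, which has neither the ketone nor the acidic C7–H. Salt 31 is silylated at C3′ (Et3SiCl, imidazole) to the 3′-O-triethylsilyl C25 phosphonium bromide F8. Wittig olefination of F7 with F8 in 1,2-epoxybutane gives the 8-hydroxy-7,8-dihydro carotenoid 3′-O-triethylsilyl ether F9. MnO2 oxidizes its polyene-conjugated allylic C8–OH (C3′ is now protected, C3–OH is not allylic) to the 3′-O-triethylsilyl ether of the target F10, and HF·pyridine/pyridine in THF at 0 °C gives 33.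

**Further compounds**

F1 | step 5 | (4R,6R)-4-hydroxy-2,2,6-trimethylcyclohexan-1-one | O=C1C(C)(C)C[C@H](O)C[C@H]1C
F2 | step 5 | (4R,6R)-4-{[tert-butyl(dimethyl)silyl]oxy}-2,2,6-trimethylcyclohexan-1-one | O=C1C(C)(C)C[C@H](O[Si](C)(C)C(C)(C)C)C[C@H]1C
F3 | step 5 | (4R)-4-{[tert-butyl(dimethyl)silyl]oxy}-2,6,6-trimethylcyclohex-1-en-1-yl trifluoromethanesulfonate | FC(F)(F)S(=O)(=O)OC1=C(C)C[C@@H](O[Si](C)(C)C(C)(C)C)CC1(C)C
F4 | step 5 | methyl 2-[(4R)-4-{[tert-butyl(dimethyl)silyl]oxy}-2,6,6-trimethylcyclohex-1-en-1-yl]acetate | COC(=O)CC1=C(C)C[C@@H](O[Si](C)(C)C(C)(C)C)CC1(C)C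
F5 | step 16 | (2E,4E)-5-[(1R,4S)-4-hydroxy-2,6,6-trimethylcyclohex-2-en-1-yl]-3-methylpenta-2,4-dienenitrile | N#C/C=C(C)/C=C/[C@H]1C(C)=C[C@@H](O)CC1(C)C
F6 | step 16 | (1R,4R)-4-[(1E,3E)-4-cyano-3-methylbuta-1,3-dien-1-yl]-3,5,5-trimethylcyclohex-2-en-1-yl 4-nitrobenzoate | N#C/C=C(C)/C=C/[C@H]1C(C)=C[C@H](OC(=O)c2ccc(cc2)[N+](=O)[O-])CC1(C)C
F7 | step 21 | (2E)-2-{1-hydroxy-2-[(4R)-4-hydroxy-2,6,6-trimethylcyclohex-1-en-1-yl]ethyl}-4-oxobut-2-en-1-yl dodecanoate | CCCCCCCCCCCC(=O)OC\C(=C/C=O)C(O)CC1=C(C)C[C@@H](O)CC1(C)C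
F8 | step 21 | {(2E,4E,6E,8E,10E,12E)-2,7,11-trimethyl-13-[(1R,4R)-2,6,6-trimethyl-4-[(triethylsilyl)oxy]cyclohex-2-en-1-yl]trideca-2,4,6,8,10,12-hexaen-1-yl}triphenylphosphonium bromide | [Br-].c1ccccc1[P+](c1ccccc1)(c1ccccc1)C/C(C)=C/C=C/C=C(C)/C=C/C=C(C)/C=C/[C@H]1C(C)=C[C@H](O[Si](CC)(CC)CC)CC1(C)C
F9 | step 21 | (3R,3′R,6′R)-3,8-dihydroxy-3′-[(triethylsilyl)oxy]-7,8-dihydro-β,ε-caroten-19-yl dodecanoate, both C8 epimers | CCCCCCCCCCCC(=O)OC\C(=C/C=C/C(C)=C/C=C/C=C(C)/C=C/C=C(C)/C=C/[C@H]1C(C)=C[C@H](O[Si](CC)(CC)CC)CC1(C)C)C(O)CC1=C(C)C[C@@H](O)CC1(C)C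
F10 | step 21 | (3R,3′R,6′R)-3-hydroxy-8-oxo-3′-[(triethylsilyl)oxy]-7,8-dihydro-β,ε-caroten-19-yl dodecanoate | CCCCCCCCCCCC(=O)OC\C(=C/C=C/C(C)=C/C=C/C=C(C)/C=C/C=C(C)/C=C/[C@H]1C(C)=C[C@H](O[Si](CC)(CC)CC)CC1(C)C)C(=O)CC1=C(C)C[C@@H](O)CC1(C)C
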